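**Plan**

Ring numbering used here: C1 carries the C7H2OBz group, C1=C2 is the alkene, then C3(OH), C4(OH), C5(OAc), C6(OBz).

- Retrosynthesis: after removal of the acyl and silyl groups and return of the C4/C5 cis-diol to an alkene, the ring is cut at C1=C2 and at C4–C5. This gives two C3 allylic alcohols: C5–C6–C1(C7) and C4–C3–C2 (penta-1,4-dien-3-ol).
- Enabling feature: the ring oxygens have the conduritol A pattern. O3 and O6 are cis across the ring on either side of C1=C2; O4 and O5 are cis to each other and trans to them. A local mirror plane therefore runs through the midpoints of C1=C2 and C4–C5, and the cis O3/O6 pair can be spanned by one silicon atom.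
- Forward: the C6 half is made in three steps and joined to penta-1,4-dien-3-ol as a diisopropylsilaketal. A double ring-closing metathesis closes first the seven-membered silaketal ring (C4=C5), then the six-membered carbocycle (C1=C2). The bridge is then removed, O3 and O6 are told apart, C4=C5 is dihydroxylated and O5 is acetylated.
- Stereochemistry: C6 from a catalytic asymmetric vinylation; C3 from C6 through the cis-spanning tether (choice between two diastereotopic vinyl groups); C4 and C5 from osmylation anti to both allylic oxygens.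

Key step: step 5

Remark: the C4–C5 bond is closed at the alkene oxidation level in step 5 and raised to the cis-diol in step 9; divinylzinc is taken as a pre-formed, salt-free reagent.

**Route**

Step 1
Reactants: 1 2-methylidenepropane-1,3-diol
Product: 2 2-(hydroxymethyl)prop-2-en-1-yl benzoate
Conditions: BzCl (0.9 equiv), Et3N, CH2Cl2, −20 to 0 °C
Reagents that add atoms: benzoyl chloride, O=C(Cl)c1ccccc1
Why: Mono-acylation of a symmetrical primary diol with a substoichiometric acid chloride (esterification) should give the mono-benzoate, which is separable from dibenzoate and recovered diol.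

Step 2
Reactants: 2 2-(hydroxymethyl)prop-2-en-1-yl benzoate
Product: 3 2-formylprop-2-en-1-yl benzoate
Conditions: Dess–Martin periodinane, CH2Cl2, 0 °C to rt
Reagents that add atoms: none
Why: Dess–Martin oxidation of a primary allylic alcohol to the enal runs under neutral conditions that should leave the allylic benzoate untouched.

Step 3
Reactants: 3 2-formylprop-2-en-1-yl benzoate
Product: 4 (3R)-3-hydroxy-2-methylidenepent-4-en-1-yl benzoate
Conditions: Zn(CH=CH2)2, (+)-3-exo-(dimethylamino)isoborneol (5 mol%), Et2O/toluene, −20 to 0 °C; aq NH4Cl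
Reagents that add atoms: divinylzinc, C=C[Zn]C=C
Why: Amino-alcohol-catalysed enantioselective 1,2-addition of an alkenylzinc to an aldehyde (Noyori/Oppolzer type) should deliver vinyl to the Re face of the enal and set the (R)-carbinol that becomes C6, the ester being inert to the organozinc.

Step 4
Reactants: 4 (3R)-3-hydroxy-2-methylidenepent-4-en-1-yl benzoate; 5 penta-1,4-dien-3-ol
Product: 7 (3R)-2-methylidene-3-{[(penta-1,4-dien-3-yloxy)di(propan-2-yl)silyl]oxy}pent-4-en-1-yl benzoate, via chlorosilyl ether 6 (not isolated)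
Conditions: iPr2SiCl2 (3 equiv), imidazole, CH2Cl2, 0 °C; excess silane removed in vacuo; then 5, imidazole, CH2Cl2, rt
Reagents that add atoms: dichlorodi(propan-2-yl)silane, CC(C)[Si](Cl)(Cl)C(C)C
Why: Stepwise silylation of two secondary alcohols with a dichlorodialkylsilane is the standard entry to unsymmetrical bis-alkoxysilanes (temporary silicon tether) and touches no stereocenter.

Step 5
Reactants: 7 (3R)-2-methylidene-3-{[(penta-1,4-dien-3-yloxy)di(propan-2-yl)silyl]oxy}pent-4-en-1-yl benzoate
Product: 9 [(1S,5R)-3,3-di(propan-2-yl)-2,4-dioxa-3-silabicyclo[3.2.2]nona-6,8-dien-6-yl]methyl benzoate, via monocyclic silaketal 8 (not isolated)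
Conditions: RuCl2(=CHPh)(H2IMes)(PCy3) (second-generation Grubbs catalyst, 10 mol%), 1,4-benzoquinone (20 mol%), toluene (2 mM), 80 °C, argon sparge
Reagents that add atoms: none
Why: The ruthenium alkylidene loads on a vinyl group and two successive [2+2]/retro-[2+2] sequences expel two molecules of ethene: the first closes the seven-membered 1,3-dioxa-2-silacyclohept-5-ene through C4=C5 (intermediate 8), the second joins the C2 vinyl to the C1 methylidene and completes the cyclohexa-1,4-diene inside a 2,4-dioxa-3-silabicyclo[3.2.2]nonadiene. The closest known reaction type is temporary silicon-tethered ring-closing metathesis of bis-allylic silaketals, including closures that select between the two vinyl groups of penta-1,4-dien-3-ol. Both rings close by ring-closing metathesis, the silaketal ring as a seven-membered cis-alkene and the carbocycle as a six-membered ring across the 4,7-positions of that ring. The new stereocenter C3 is fixed by C6 through the tether, because only the monocycle whose two alkenyl groups are cis across the O–Si–O unit can reach the second closure, while the trans isomer can return to 7 by ring opening with the ruthenium methylidene. The step needs ring closure to win over oligomerisation and over alkene migration toward an aromatic product, which high dilution, the short tether and 1,4-benzoquinone as hydride scavenger should secure. The 1,1-disubstituted C1 alkene reacts last, so the trisubstituted C1=C2 bond is made intramolecularly in the most pre-organised intermediate.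

Step 6
Reactants: 9 [(1S,5R)-3,3-di(propan-2-yl)-2,4-dioxa-3-silabicyclo[3.2.2]nona-6,8-dien-6-yl]methyl benzoate
Product: 10 [(3S,6R)-3,6-dihydroxycyclohexa-1,4-dien-1-yl]methyl benzoate (cis-diol)
Conditions: Et3N·3HF, Et3N, THF, 0 °C to rt
Reagents that add atoms: none
Why: Fluoride cleavage of the dialkoxysilane under near-neutral conditions should free the cis-1,4-diol without benzoate migration and without acid-induced dehydration of the bis-allylic carbinols to an arene.

Step 7
Reactants: 10 [(3S,6R)-3,6-dihydroxycyclohexa-1,4-dien-1-yl]methyl benzoate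
Product: 11 [(3S,6R)-3-{[tert-butyl(dimethyl)silyl]oxy}-6-hydroxycyclohexa-1,4-dien-1-yl]methyl benzoate
Conditions: TBSCl (1.05 equiv), imidazole, DMF, −20 °C
Reagents that add atoms: tert-butyl(chloro)dimethylsilane, CC(C)(C)[Si](C)(C)Cl
Why: Silylation with a bulky chlorosilane should select the C3 hydroxyl, whose alkene neighbour C2 carries only hydrogen, over the C6 hydroxyl, which is flanked by the substituted alkene carbon C1.

Step 8
Reactants: 11 [(3S,6R)-3-{[tert-butyl(dimethyl)silyl]oxy}-6-hydroxycyclohexa-1,4-dien-1-yl]methyl benzoate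
Product: 12 [(3S,6R)-6-(benzoyloxy)-3-{[tert-butyl(dimethyl)silyl]oxy}cyclohexa-1,4-dien-1-yl]methyl benzoate
Conditions: BzCl, pyridine, DMAP (cat.), CH2Cl2, 0 °C
Reagents that add atoms: benzoyl chloride, O=C(Cl)c1ccccc1
Why: DMAP-catalysed acylation of the one remaining secondary allylic alcohol installs the C6 benzoate under basic conditions that the acid-sensitive diene should tolerate.

Step 9
Reactants: 12 [(3S,6R)-6-(benzoyloxy)-3-{[tert-butyl(dimethyl)silyl]oxy}cyclohexa-1,4-dien-1-yl]methyl benzoate
Product: 13 [(3R,4R,5S,6S)-6-(benzoyloxy)-3-{[tert-butyl(dimethyl)silyl]oxy}-4,5-dihydroxycyclohex-1-en-1-yl]methyl benzoate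
Conditions: OsO4 (5 mol%), NMO, acetone/H2O, 0 °C
Reagents that add atoms: osmium tetroxide, O=[Os](=O)(=O)=O; N-methylmorpholine N-oxide, C[N+]1([O-])CCOCC1; water, O
Why: Upjohn dihydroxylation should occur at the disubstituted C4=C5 alkene (C1=C2 is trisubstituted, more hindered and carries three allylic oxygens) and anti to both allylic oxygens (Kishi's empirical rule), which sets C4 and C5 as the cis-diol trans to O3 and O6.

Step 10
Reactants: 13 [(3R,4R,5S,6S)-6-(benzoyloxy)-3-{[tert-butyl(dimethyl)silyl]oxy}-4,5-dihydroxycyclohex-1-en-1-yl]methyl benzoate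
Product: 15 [(3R,4R,5S,6S)-5-(acetyloxy)-6-(benzoyloxy)-3-{[tert-butyl(dimethyl)silyl]oxy}-4-hydroxycyclohex-1-en-1-yl]methyl benzoate, via cyclic orthoacetate 14 (not isolated)
Conditions: MeC(OMe)3, CSA (cat.), CH2Cl2, rt; then AcOH/H2O 4:1, 0 °C
Reagents that add atoms: trimethyl orthoacetate, COC(C)(OC)OC; water, O
Why: Transorthoesterification gives the cyclic orthoacetate of the cis-diol, and its mild hydrolysis should break the equatorial C–O bond and leave the axial acetate, which is O5 in the half-chair that keeps the C6 benzoate pseudoaxial (allylic 1,2-strain with C7) and the C3 silyl ether pseudoequatorial.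

Step 11
Reactants: 15 [(3R,4R,5S,6S)-5-(acetyloxy)-6-(benzoyloxy)-3-{[tert-butyl(dimethyl)silyl]oxy}-4-hydroxycyclohex-1-en-1-yl]methyl benzoate
Product: 16 [(3R,4S,5S,6S)-5-(acetyloxy)-6-(benzoyloxy)-3,4-dihydroxycyclohex-1-en-1-yl]methyl benzoate
Conditions: HF·pyridine, pyridine, THF, 0 °C to rt
Reagents that add atoms: none
Why: Fluoride cleavage of the secondary silyl ether under mildly acidic conditions should free O3 without base-promoted migration of the cis-vicinal acetate or of the benzoates.

**Compound list**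

1 | 2-methylidenepropane-1,3-diol | C=C(CO)CO | starting material
2 | 2-(hydroxymethyl)prop-2-en-1-yl benzoate | C=C(CO)COC(=O)c1ccccc1 | intermediate
3 | 2-formylprop-2-en-1-yl benzoate | C=C(C=O)COC(=O)c1ccccc1 | intermediate
4 | (3R)-3-hydroxy-2-methylidenepent-4-en-1-yl benzoate | C=C(COC(=O)c1ccccc1)[C@@H](C=C)O | intermediate
5 | penta-1,4-dien-3-ol | C=CC(O)C=C | starting material
6 | (3R)-3-{[chlorodi(propan-2-yl)silyl]oxy}-2-methylidenepent-4-en-1-yl benzoate | C=C(COC(=O)c1ccccc1)[C@@H](C=C)O[Si](Cl)(C(C)C)C(C)C | intermediate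
7 | (3R)-2-methylidene-3-{[(penta-1,4-dien-3-yloxy)di(propan-2-yl)silyl]oxy}pent-4-en-1-yl benzoate | C=C(COC(=O)c1ccccc1)[C@@H](C=C)O[Si](OC(C=C)C=C)(C(C)C)C(C)C | intermediate
8 | 2-[(4R,7R)-7-ethenyl-2,2-di(propan-2-yl)-4,7-dihydro-1,3,2-dioxasilepin-4-yl]prop-2-en-1-yl benzoate (cis) | C=C(COC(=O)c1ccccc1)[C@H]1C=C[C@@H](C=C)O[Si](C(C)C)(C(C)C)O1 | intermediate
9 | [(1S,5R)-3,3-di(propan-2-yl)-2,4-dioxa-3-silabicyclo[3.2.2]nona-6,8-dien-6-yl]methyl benzoate | O=C(OCC1=C[C@@H]2C=C[C@H]1O[Si](C(C)C)(C(C)C)O2)c1ccccc1 | intermediate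
10 | [(3S,6R)-3,6-dihydroxycyclohexa-1,4-dien-1-yl]methyl benzoate | O=C(OCC1=C[C@@H](O)C=C[C@H]1O)c1ccccc1 | intermediate
11 | [(3S,6R)-3-{[tert-butyl(dimethyl)silyl]oxy}-6-hydroxycyclohexa-1,4-dien-1-yl]methyl benzoate | O=C(OCC1=C[C@@H](O[Si](C)(C)C(C)(C)C)C=C[C@H]1O)c1ccccc1 | intermediate
12 | [(3S,6R)-6-(benzoyloxy)-3-{[tert-butyl(dimethyl)silyl]oxy}cyclohexa-1,4-dien-1-yl]methyl benzoate | O=C(OCC1=C[C@@H](O[Si](C)(C)C(C)(C)C)C=C[C@H]1OC(=O)c1ccccc1)c1ccccc1 | intermediate
13 | [(3R,4R,5S,6S)-6-(benzoyloxy)-3-{[tert-butyl(dimethyl)silyl]oxy}-4,5-dihydroxycyclohex-1-en-1-yl]methyl benzoate | O[C@H]1[C@@H](O)[C@H](O[Si](C)(C)C(C)(C)C)C=C(COC(=O)c2ccccc2)[C@@H]1OC(=O)c1ccccc1 | intermediate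
14 | cyclic orthoacetate of 13 (O4 and O5 joined through C(CH3)(OCH3), either configuration at that carbon) | COC1(C)O[C@H]2[C@@H](O1)[C@H](O[Si](C)(C)C(C)(C)C)C=C(COC(=O)c1ccccc1)[C@@H]2OC(=O)c1ccccc1 | intermediate
15 | [(3R,4R,5S,6S)-5-(acetyloxy)-6-(benzoyloxy)-3-{[tert-butyl(dimethyl)silyl]oxy}-4-hydroxycyclohex-1-en-1-yl]methyl benzoate | CC(=O)O[C@H]1[C@@H](O)[C@H](O[Si](C)(C)C(C)(C)C)C=C(COC(=O)c2ccccc2)[C@@H]1OC(=O)c1ccccc1 | intermediate
16 | [(3R,4S,5S,6S)-5-(acetyloxy)-6-(benzoyloxy)-3,4-dihydroxycyclohex-1-en-1-yl]methyl benzoate | CC(=O)O[C@H]1[C@@H](O)[C@H](O)C=C(COC(=O)c2ccccc2)[C@@H]1OC(=O)c1ccccc1 | target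

**Step count**

Total step count: 11. Longest linear sequence: 11 steps (1 to 16); penta-1,4-dien-3-ol (5) enters at step 4.

**Steps most likely to fail**

Step 5. The first closure may not discriminate between the two diastereotopic vinyl groups, and the second closure to the bridged ring may be slow, so that oligomerisation or alkene migration takes over. Fallback: setting out from 7, the two closures are separated. RuCl2(=CHPh)(PCy3)2 (first-generation Grubbs catalyst) in CH2Cl2 at 40 °C, which does not engage the 1,1-disubstituted alkene, should stop at the monocyclic silaketal 8, now isolated and freed of its trans isomer by chromatography. Et3N·3HF then removes the silicon to give (3R,4Z,6R)-3,6-dihydroxy-2-methylideneocta-4,7-dien-1-yl benzoate F1, whose Z-alkene was templated by the tether. An ordinary untethered ring-closing metathesis of F1 with RuCl2(=CHPh)(H2IMes)(PCy3) closes the six-membered ring as an unbridged cyclohexa-1,4-diene and rejoins the route at 10.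

Step 7. Site selectivity between the two secondary allylic hydroxyls may be insufficient in the silylation. Fallback: setting out from 10, K2CO3 in MeOH removes the primary benzoate to give (1R,4S)-2-(hydroxymethyl)cyclohexa-2,5-diene-1,4-diol F2. 2,2-Dimethoxypropane with PPTS then locks the 1,3-related O6 and O7 into the six-membered acetonide (6S,8aR)-2,2-dimethyl-6,8a-dihydro-4H-1,3-benzodioxin-6-ol F3, which leaves O3 as the only free hydroxyl. TBSCl with imidazole gives tert-butyl{[(6S,8aR)-2,2-dimethyl-6,8a-dihydro-4H-1,3-benzodioxin-6-yl]oxy}dimethylsilane F4. PPTS in MeOH removes the acetonide to give (1R,4S)-4-{[tert-butyl(dimethyl)silyl]oxy}-2-(hydroxymethyl)cyclohexa-2,5-dien-1-ol F5. BzCl (2.2 equiv) with pyridine and DMAP then installs both benzoates at once and rejoins the route at 12.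

Step 10. The orthoester may collapse in the wrong direction, or the acetyl group may migrate between the cis-vicinal oxygens. Fallback: setting out from 12, the silyl ether is removed first with Et3N·3HF to give [(3S,6R)-6-(benzoyloxy)-3-hydroxycyclohexa-1,4-dien-1-yl]methyl benzoate F6. Osmylation (OsO4, NMO), again anti to the allylic oxygens, gives [(3R,4S,5S,6S)-6-(benzoyloxy)-3,4,5-trihydroxycyclohex-1-en-1-yl]methyl benzoate F7. Butane-2,3-dione, HC(OMe)3 and CSA in MeOH should protect only the trans-diequatorial O3/O4 pair, which the cis O4/O5 pair cannot match, giving the 3,4-O-(2,3-dimethoxybutane-2,3-diyl) acetal of F7 F8 with O5 as the only free hydroxyl. Ac2O in pyridine gives the 5-O-acetyl derivative of that acetal F9. TFA/H2O removes the diacetal and arrives at 16.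

**Further compounds**

F1 | step 5 | (3R,4Z,6R)-3,6-dihydroxy-2-methylideneocta-4,7-dien-1-yl benzoate | C=C(COC(=O)c1ccccc1)[C@H](O)/C=C\[C@H](O)C=C
F2 | step 7 | (1R,4S)-2-(hydroxymethyl)cyclohexa-2,5-diene-1,4-diol | OCC1=C[C@@H](O)C=C[C@H]1O
F3 | step 7 | (6S,8aR)-2,2-dimethyl-6,8a-dihydro-4H-1,3-benzodioxin-6-ol | CC1(C)OCC2=C[C@@H](O)C=C[C@H]2O1
F4 | step 7 | tert-butyl{[(6S,8aR)-2,2-dimethyl-6,8a-dihydro-4H-1,3-benzodioxin-6-yl]oxy}dimethylsilane | CC1(C)OCC2=C[C@@H](O[Si](C)(C)C(C)(C)C)C=C[C@H]2O1
F5 | step 7 | (1R,4S)-4-{[tert-butyl(dimethyl)silyl]oxy}-2-(hydroxymethyl)cyclohexa-2,5-dien-1-ol | OCC1=C[C@@H](O[Si](C)(C)C(C)(C)C)C=C[C@H]1O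
F6 | step 10 | [(3S,6R)-6-(benzoyloxy)-3-hydroxycyclohexa-1,4-dien-1-yl]methyl benzoate | O=C(OCC1=C[C@@H](O)C=C[C@H]1OC(=O)c1ccccc1)c1ccccc1
F7 | step 10 | [(3R,4S,5S,6S)-6-(benzoyloxy)-3,4,5-trihydroxycyclohex-1-en-1-yl]methyl benzoate | O[C@H]1[C@@H](O)[C@H](O)C=C(COC(=O)c2ccccc2)[C@@H]1OC(=O)c1ccccc1
F8 | step 10 | 3,4-O-(2,3-dimethoxybutane-2,3-diyl) acetal of F7 | O[C@H]1[C@@H](OC(C)(OC)C(C)(OC)O2)[C@H]2C=C(COC(=O)c2ccccc2)[C@@H]1OC(=O)c1ccccc1
F9 | step 10 | 5-O-acetyl derivative of F8 | CC(=O)O[C@H]1[C@@H](OC(C)(OC)C(C)(OC)O2)[C@H]2C=C(COC(=O)c2ccccc2)[C@@H]1OC(=O)c1ccccc1
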